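**Retrosynthetic overview**
1. Target 10 comes from pentabenzyl ether 9 by one global hydrogenolysis.
2. Flavone 9 comes from 2'-hydroxychalcone 8 by oxidative ring closure through the only free phenol, which sits next to the benzyl group and so fixes it at C8.
3. Chalcone 8 comes from the key C–C bond (future C2–C3) by Claisen–Schmidt aldol condensation of ring A ketone 6 with ring B aldehyde 7.
4. Ketone 6 comes from Negishi coupling of iodide 3 with benzylzinc 5; 3 comes from ortho-iodination of 2, and 2 from selective dibenzylation of phloroacetophenone 1.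
5. Rings A, B and the benzyl ring are bought preformed; the pyranone ring C is the only ring built (step 5).

Assumption: the target has no stereocentre and is achiral, so no enantiocontrol is needed; the only stereo-element on the route is the E double bond of chalcone 8.

**Step 1**
Reactants: 1 1-(2,4,6-trihydroxyphenyl)ethanone (phloroacetophenone)
Product: 2 1-[2,4-bis(benzyloxy)-6-hydroxyphenyl]ethanone
Conditions: BnBr (2.05 equiv), K2CO3 (2.2 equiv), DMF, 0 °C to rt, 16 h
Reagents that add atoms: benzyl bromide, BrCc1ccccc1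
Why: Williamson etherification in which the 4-OH and one ortho-OH are alkylated while the remaining ortho-OH, locked in a hydrogen bond to the acetyl C=O, stays free.

**Step 2**
Reactants: 2 1-[2,4-bis(benzyloxy)-6-hydroxyphenyl]ethanone
Product: 3 1-[4,6-bis(benzyloxy)-2-hydroxy-3-iodophenyl]ethanone
Conditions: BnMe3N+ ICl2− (1.05 equiv), CaCO3 (1.5 equiv), CH2Cl2/MeOH 5:2, rt, 3 h; aq Na2S2O3
Reagents that add atoms: benzyltrimethylammonium dichloroiodate, C[N+](C)(C)Cc1ccccc1.Cl[I-]Cl
Why: Electrophilic aromatic iodination that, for 2-hydroxy-4,6-dialkoxyacetophenones with this mild buffered reagent, goes ortho to the free chelated phenol (C3), to be confirmed by NOE of the remaining ring proton to both OCH2Ph groups.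

**Step 3**
Reactants: 3 1-[4,6-bis(benzyloxy)-2-hydroxy-3-iodophenyl]ethanone; 4 1-(benzyloxy)-4-(chloromethyl)benzene
Product: 6 1-[4,6-bis(benzyloxy)-3-[4-(benzyloxy)benzyl]-2-hydroxyphenyl]ethanone, via 4-(benzyloxy)benzylzinc chloride 5 (not isolated)
Conditions: 4 (2.5 equiv), Zn dust (3.8 equiv), LiCl (3.8 equiv), THF, 25 °C, 4 h; then the solution of 5 (2.0 equiv) added slowly to 3, Pd(OAc)2 (2 mol %), SPhos (2-dicyclohexylphosphino-2',6'-dimethoxybiphenyl, 4 mol %), THF, 25 °C, 12 h; aq NH4Cl
Reagents that add atoms: none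
Why: LiCl-promoted zinc insertion gives the benzylic zinc chloride, which undergoes a Negishi cross-coupling at the hindered electron-rich iodide; the organozinc tolerates the ketone, and the excess covers any protonation by the phenol.

**Step 4**
Reactants: 6 1-[4,6-bis(benzyloxy)-3-[4-(benzyloxy)benzyl]-2-hydroxyphenyl]ethanone; 7 3,4-bis(benzyloxy)benzaldehyde
Product: 8 (E)-1-[4,6-bis(benzyloxy)-3-[4-(benzyloxy)benzyl]-2-hydroxyphenyl]-3-[3,4-bis(benzyloxy)phenyl]prop-2-en-1-one
Conditions: 7 (1.2 equiv), KOH (10 equiv, 50% aq), EtOH/THF 1:1, rt, 36 h; then 1 M HCl to pH 4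
Reagents that add atoms: none
Why: Claisen–Schmidt aldol condensation of the methyl ketone enolate with a non-enolisable aldehyde, where E1cB dehydration gives the conjugated E-enone under thermodynamic control (any flavanone formed by ring closure converges in step 5).

**Step 5**
Reactants: 8 the E-chalcone from step 4
Product: 9 5,7-bis(benzyloxy)-8-[4-(benzyloxy)benzyl]-2-[3,4-bis(benzyloxy)phenyl]-4H-chromen-4-one
Conditions: I2 (10 mol %), DMSO, 120 °C, 3 h; aq Na2S2O3
Reagents that add atoms: none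
Why: Iodine-catalysed oxidative cyclisation of a 2'-hydroxychalcone, with oxa-Michael closure through the only free phenol and dehydrogenation to the flavone, DMSO being the terminal oxidant that returns HI to I2.

**Step 6**
Reactants: 9 the pentabenzyl flavone from step 5
Product: 10 8-(4-hydroxybenzyl)luteolin, 2-(3,4-dihydroxyphenyl)-5,7-dihydroxy-8-(4-hydroxybenzyl)-4H-chromen-4-one
Conditions: H2 (1 atm), 10% Pd/C, THF/MeOH 1:1, rt, 8 h; filter through Celite
Reagents that add atoms: none
Why: Catalytic hydrogenolysis cleaves all five benzylic C–O bonds under neutral conditions, while the diarylmethane C–C bonds and the flavone enone are untouched at 1 atm and room temperature.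

**Compound list**
1 | 1-(2,4,6-trihydroxyphenyl)ethanone | CC(=O)c1c(O)cc(O)cc1O | starting material
2 | 1-[2,4-bis(benzyloxy)-6-hydroxyphenyl]ethanone | CC(=O)c1c(O)cc(OCc2ccccc2)cc1OCc1ccccc1 | intermediate
3 | 1-[4,6-bis(benzyloxy)-2-hydroxy-3-iodophenyl]ethanone | CC(=O)c1c(O)c(I)c(OCc2ccccc2)cc1OCc1ccccc1 | intermediate
4 | 1-(benzyloxy)-4-(chloromethyl)benzene (4-(benzyloxy)benzyl chloride) | ClCc1ccc(OCc2ccccc2)cc1 | starting material
5 | 4-(benzyloxy)benzylzinc chloride (THF solution, not isolated) | Cl[Zn]Cc1ccc(OCc2ccccc2)cc1 | intermediate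
6 | 1-[4,6-bis(benzyloxy)-3-[4-(benzyloxy)benzyl]-2-hydroxyphenyl]ethanone | CC(=O)c1c(O)c(Cc2ccc(OCc3ccccc3)cc2)c(OCc2ccccc2)cc1OCc1ccccc1 | intermediate
7 | 3,4-bis(benzyloxy)benzaldehyde | O=Cc1ccc(OCc2ccccc2)c(OCc2ccccc2)c1 | starting material
8 | (E)-1-[4,6-bis(benzyloxy)-3-[4-(benzyloxy)benzyl]-2-hydroxyphenyl]-3-[3,4-bis(benzyloxy)phenyl]prop-2-en-1-one | O=C(/C=C/c1ccc(OCc2ccccc2)c(OCc2ccccc2)c1)c1c(O)c(Cc2ccc(OCc3ccccc3)cc2)c(OCc2ccccc2)cc1OCc1ccccc1 | intermediate
9 | 5,7-bis(benzyloxy)-8-[4-(benzyloxy)benzyl]-2-[3,4-bis(benzyloxy)phenyl]-4H-chromen-4-one | O=c1cc(-c2ccc(OCc3ccccc3)c(OCc3ccccc3)c2)oc2c(Cc3ccc(OCc4ccccc4)cc3)c(OCc3ccccc3)cc(OCc3ccccc3)c12 | intermediate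
10 | 8-(4-hydroxybenzyl)luteolin (achiral) | O=c1cc(-c2ccc(O)c(O)c2)oc2c(Cc3ccc(O)cc3)c(O)cc(O)c12 | target

**Totals**
Total step count: 6 (the zinc reagent 5 is generated and consumed within step 3).
Longest linear sequence: 6 steps (1 → 2 → 3 → 6 → 8 → 9 → 10).

**Three steps most likely to fail, with fallbacks**

Step 3 (Negishi coupling on a di-ortho-substituted iodide carrying a free phenol; risk of stalled coupling or protodeiodination). The fallback sets out from 3 and comes back at 9, with the coupling moved to the flavone stage where the iodide is non-phenolic and electron-poorer. Claisen–Schmidt condensation of 3 with 7 (KOH, EtOH/THF, rt) gives (E)-1-[4,6-bis(benzyloxy)-2-hydroxy-3-iodophenyl]-3-[3,4-bis(benzyloxy)phenyl]prop-2-en-1-one F2. Oxidative cyclisation (I2 10 mol %, DMSO, 120 °C) closes the ring through the phenol next to iodine and gives 5,7-bis(benzyloxy)-2-[3,4-bis(benzyloxy)phenyl]-8-iodo-4H-chromen-4-one F3. Negishi coupling of F3 with zinc reagent 5 (Pd(OAc)2, SPhos, THF, 25 to 50 °C) then gives 9.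

Step 2 (iodination; risk of a C3/C5 mixture or di-iodination). The fallback sets out from 1 and comes back at 6, avoiding halogenation and cross-coupling altogether. The benzyl group is put on the symmetrical ring of 1, where C3 and C5 are equivalent. Friedel–Crafts C-benzylation of 1 (3 equiv) with commercial 4-(benzyloxy)benzyl alcohol (BF3·OEt2, dioxane, rt) gives 1-[3-[4-(benzyloxy)benzyl]-2,4,6-trihydroxyphenyl]ethanone F1. O-Benzylation of F1 (BnBr 2.05 equiv, K2CO3, DMF, rt) should take the 4-OH and the less hindered 6-OH, leaving the 2-OH that is flanked by the C-benzyl group and chelated to the acetyl, which is 6. Which ortho-OH stays free is the uncertain point of this fallback and must be checked by NOE of H-5 to both OCH2Ph groups.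

Step 5 (I2/DMSO at 120 °C in the presence of five benzyl ethers; risk of cleavage of the ether ortho to the carbonyl before ring closure, or ring iodination). The fallback sets out from 6 and comes back at 9, building ring C by Claisen acylation and cyclodehydration instead of oxidation. Commercial 3,4-bis(benzyloxy)benzoic acid is converted with oxalyl chloride (cat. DMF, CH2Cl2, rt) into 3,4-bis(benzyloxy)benzoyl chloride F4. The dianion of 6 (LiN(SiMe3)2 3.2 equiv, THF, −78 °C) is C-acylated with F4 (−78 °C to rt) to give 1-[4,6-bis(benzyloxy)-3-[4-(benzyloxy)benzyl]-2-hydroxyphenyl]-3-[3,4-bis(benzyloxy)phenyl]propane-1,3-dione F5; any O-aroyl ester rearranges to the same diketone under the excess base. Cyclodehydration of F5 (p-TsOH·H2O 10 mol %, toluene, 90 °C) gives 9.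

**Further compounds**
F1 | step 2 | 1-[3-[4-(benzyloxy)benzyl]-2,4,6-trihydroxyphenyl]ethanone | CC(=O)c1c(O)cc(O)c(Cc2ccc(OCc3ccccc3)cc2)c1O
F2 | step 3 | (E)-1-[4,6-bis(benzyloxy)-2-hydroxy-3-iodophenyl]-3-[3,4-bis(benzyloxy)phenyl]prop-2-en-1-one | O=C(/C=C/c1ccc(OCc2ccccc2)c(OCc2ccccc2)c1)c1c(O)c(I)c(OCc2ccccc2)cc1OCc1ccccc1
F3 | step 3 | 5,7-bis(benzyloxy)-2-[3,4-bis(benzyloxy)phenyl]-8-iodo-4H-chromen-4-one | O=c1cc(-c2ccc(OCc3ccccc3)c(OCc3ccccc3)c2)oc2c(I)c(OCc3ccccc3)cc(OCc3ccccc3)c12
F4 | step 5 | 3,4-bis(benzyloxy)benzoyl chloride | O=C(Cl)c1ccc(OCc2ccccc2)c(OCc2ccccc2)c1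
F5 | step 5 | 1-[4,6-bis(benzyloxy)-3-[4-(benzyloxy)benzyl]-2-hydroxyphenyl]-3-[3,4-bis(benzyloxy)phenyl]propane-1,3-dione | O=C(CC(=O)c1ccc(OCc2ccccc2)c(OCc2ccccc2)c1)c1c(O)c(Cc2ccc(OCc3ccccc3)cc2)c(OCc2ccccc2)cc1OCc1ccccc1
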